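**Gas ratio.** A ratio had to settle my next run: what the solution asks of the gas against what the gas can bring.

G 0.085 M; J 9.5 mM (held); time 4.0 h

    J ⇌ Q, rate k1*(csat - [Q]) (k1 = 0.0933 min⁻¹, csat = 9.5 mM)
    G + Q → G.Q (k2 = 0.249 M⁻¹ min⁻¹)
    Q + G.Q ⇌ Q.G.Q, settled at all times (K3 = 1200 M⁻¹)
    G.Q ⇌ L (K4 = 1.92, k4 = 8.14 × 10⁻⁴ min⁻¹)

- for G.Q the Q.G.Q is counted in
- at the start none of Q is dissolved
- run time (flask): 4.0 h

- green: doubling the transfer coefficient of step 1, all else as stated
- blue: doubling the saturation concentration of J, all else as stated

- G.Q and Q.G.Q together at 4.0 h, in percent of the G charged
- the change that raises the amount of G.Q and Q.G.Q together at 4.0 h, in percent of the G charged most ("none" if none brings more than 2 percentage points) (green / blue / none)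
- amount of G.Q and Q.G.Q together at 4.0 h, in percent of the G charged, after blue

**Hand reckoning.** I took two Q per G, times the uptake constant and the G charged, over the transfer coefficient, which came to 0.454: the gas ratio. Setting supply equal to uptake put dissolved Q at saturation over one plus that ratio, 6.54 mM. I counted two Q because the balance constant times that level is 7.84, more than one, so the balance lies towards Q.G.Q. At a steady level G falls in a pseudo-first-order way with 0.0976 h⁻¹, which gave 32.3% of the G taken up by 4.0 h. I dropped the leak to L as a small correction because at that level the balance leaves free just 11.3% of the product, and the half-life of free G.Q by that step alone, forward rate only, is 14 h, longer than the run.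

**Next charge.** Blue leaves the ratio unchanged and raises the rate constant for G to 0.195 h⁻¹, giving 54.2%. Green halves the ratio, which lifts the level to 7.74 mM and gives 37.0%. Blue gained more than green, so I chose blue.

**The forecast.** It gave 32%, chose blue and put blue at 56%, above my blue figure. Its ground: “Doubling csat doubles the driving force and raises Q at every point in the run”.

**The result.** The simulation gave 33.0% for the flask and chose blue, worth 24 percentage points against 4.5 points for green, with 56.6% after blue.

**Ten hours.** So blue was the run to charge: the flask still held 66.7% of its G free at 4.00 h. With that G in the ratio, the level came to 7.29 mM against 0.00736 M of Q in the flask. The neighbouring flask, the same charge read at 10 h, stood at 65.4% for G.Q and Q.G.Q together, where my steady level gave 62.3%. It had 33.0% of its G left; the ratio on that G gave 8.26 mM, and Q there read 0.00831 M.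

(The constants used here are those of an exercise; what happens was integrated by code.)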